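The west run had twice the X of the south-east run, yet its late ratio of Z to E, 2.32, matched the south-east one, 2.31, and with that the meeting opened.

| flask | Z | X | temperature | remark | time |
|---|---|---|---|---|---|
| south | 0.10 M | 0.30 M | 45 °C | run made earlier |  |
| south-east | 0.050 M | 0.30 M | 60 °C | run made earlier |  |
| north-east | 0.075 M | 0.30 M | 45 °C | run made earlier |  |
| west | 0.10 M | 0.60 M | 60 °C | run made earlier |  |
| alpha | 0.10 M | 0.300 M (fed, over 50 h) |  | the addition at 40 °C, then warmed to 60 °C; the feed brings no volume worth counting | 2.5 d |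
| zeta | 0.10 M (fed, over 50 h) | 0.300 M | 60 °C | all else is in the flask from the start; the feed brings no volume worth counting | 2.5 d |
| theta | 0.10 M | 0.300 M (fed, over 50 h) | 60 °C | all else is in the flask from the start; the feed brings no volume worth counting | 2.5 d |
| beta | 0.10 M | 0.300 M | 60 °C | everything together at the start | 2.5 d |

- south (time / d: E / %, Z / %): 0.417: 8.7, 88.6; 1.04: 15.0, 74.4; 2.00: 16.5, 58.8; 5.00: 11.5, 31.6
- south-east (time / h: E / %, Z / %): 5.00: 14.4, 77.4; 12.0: 17.1, 54.9; 25.0: 11.0, 30.2; 40.0: 7.1, 16.4
- north-east (time / d: E / %, Z / %): 0.250: 6.1, 92.6; 0.500: 10.4, 86.0; 1.25: 15.4, 70.7; 4.00: 13.4, 36.2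
- west (time / h: E / %, Z / %): 10.0: 14.3, 38.1; 20.0: 6.8, 15.8; 25.0: 4.6, 10.1; 40.0: 1.6, 2.6

(readings scatter by 0.5 percentage points)

* the flask with the highest amount of E, in percent of the Z charged ("all alike" if they lie within 1.5 percentage points) (alpha / zeta / theta / beta / all alike)
* final E, as a percentage of the Z charged, in alpha
* final E, as a percentage of the Z charged, in zeta
* final E, as a percentage of the Z charged, in theta
* final E, as a percentage of the Z charged, in beta

- what was read earlier has a scatter of 0.5 percentage points, one standard deviation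
- a reading or a percentage of E counts all its forms, free or not

The kineticist drew the zero of the scale first. If E were used as readily as Z, the selectivity factor κ, the rate constant for using E over that for making it, would be 1, and E would top out at 36.8% of the charge. She then argued from the tail of a run, where E and Z fall in proportion. E lost per Z lost is κE/Z − 1, which must equal E/Z there, so κ = 1 + Z/E. The south-east reading at 40.0 h gives 3.31.

For a flask holding its Z from the start, with E made from Z and lost in one further step, she wrote the curve with Z and E as fractions of the charge: E = (Z − Z^κ)/(κ − 1). On this curve, with κ as read, the top lies where E = Z/κ, at Z 59.6% and E 18.0%, and the tail is E ≈ Z/(κ − 1).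

The process chemist replied that if making and using E both go with [X] alike, a feed of X changes how fast a flask moves along this curve, but not the curve, and he set zeta apart, its Z arriving by feed. He pointed out that the south run, at 45 °C with Z 0.10 M, still held Z 58.8% at 2.00 d, whereas the south-east run, at 60 °C with Z 0.050 M, held 54.9% at 12.0 h. He took this as a sign that warmth speeds the walk along the curve, though the charges of Z differ too, and he expected alpha, fed at 40 °C, colder than the 60 °C of zeta and theta, to stand nearest the top, and they committed to that.

The forecast read alpha highest, with alpha 16.8%, zeta 11%, theta 11.4% and beta 6.4%, holding that “E depends mainly on how far Z has gone”.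

The flasks give alpha highest: alpha 16.9%, zeta 10.3%, theta 10.7%, beta 5.36%. Alpha held Z 84.0% when its feed ended and 53.1% at the asked time.

    Z + X → E + D (k = 0.174 M⁻¹ h⁻¹, Ea = 88.0 kJ mol⁻¹)
    Z + X → Q + D (k = 0.00886 M⁻¹ h⁻¹, Ea = 78.0 kJ mol⁻¹)
    X + E → L + D (k = 0.459 M⁻¹ h⁻¹, Ea = 84.0 kJ mol⁻¹)
    X + Q → L + D (k = 0.159 M⁻¹ h⁻¹, Ea = 92.0 kJ mol⁻¹)
    X + E → J (k = 0.139 M⁻¹ h⁻¹, Ea = 91.0 kJ mol⁻¹)
    G ⇌ E, rate k6*(cs6 - [E]) while solid is left; crystals form when [E] > cs6 (solubility = 0.0590 M, k = 10.6 h⁻¹)
    (constants at 60 °C)

Beta ended with Z 12.9%, and the tail rule with κ = 3.31 gives E 5.58%.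

Beta left until 10 d holds Z 0.36%, so the same rule gives E 0.156%. The computed flask holds 0.152%.

The numbers in the tables are calculated for an exercise; scatter was added.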